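**Retrosynthetic overview**

- Target 16 is traced back through ester methanolysis, Sandmeyer bromination, amine-directed dibromination, nitro reduction and O-acetylation to nitrophenol 10. A single nitrogen at C5' of ring B therefore programmes the three adjacent bromines C4'–C6'.
- Nitrophenol 10 is cut at C3'–C4' and C1'–C6' ([3+3] benzannulation). The run C1'(O-aryl)–C2'(OH)–C3'(H) of ring B is the aryloxyacetone 6 in disguise, and C4'–C5'(NO2)–C6' is sodium nitromalonaldehyde 7; this is the feature on which the route rests.
- Ketone 6 comes from phenol 4 and chloroacetone 5 by SN2 at a primary carbon, so the bridging oxygen needs no hindered aryl–oxygen coupling. Phenol 4 comes from 3,5-dibromosalicylaldehyde 1 by O-methylation and Baeyer–Villiger oxidation.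
- Ring order: ring A is bought intact; ring B is the only ring formed (step 4).

Key step: step 4

Remark: sodium nitromalonaldehyde is used as its commercial monohydrate, which is heat- and shock-sensitive and is handled in solution. Ring B is labelled C1' (bridging oxygen), C2' (OH), C3' (H), C4'–C6' (Br). The target has no stereocentre.

**Route**

Step 1
Reactants: 1 3,5-dibromosalicylaldehyde
Product: 2 3,5-dibromo-2-methoxybenzaldehyde
Conditions: MeI, K2CO3, DMF, rt → 40 °C
Reagents that add atoms: iodomethane, CI
Why: Williamson O-methylation of the acidic salicylaldehyde phenoxide with the small electrophile MeI; the aldehyde and aryl bromides are inert to K2CO3.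

Step 2
Reactants: 2 3,5-dibromo-2-methoxybenzaldehyde
Product: 4 3,5-dibromo-2-methoxyphenol, via 3,5-dibromo-2-methoxyphenyl formate 3 (not isolated)
Conditions: mCPBA, CH2Cl2, reflux; aq. Na2S2O3/NaHCO3 wash; then MeOH, cat. HCl, rt
Reagents that add atoms: 3-chloroperoxybenzoic acid (mCPBA), OOC(=O)c1cccc(Cl)c1
Why: Baeyer–Villiger oxidation in which the aryl group, helped by its ortho-methoxy donor, migrates to oxygen in the Criegee adduct to give formate 3, which acid-catalysed methanolysis cleaves; aryl bromides and the methyl ether are untouched.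

Step 3
Reactants: 4 3,5-dibromo-2-methoxyphenol; 5 chloroacetone
Product: 6 1-(3,5-dibromo-2-methoxyphenoxy)propan-2-one
Conditions: K2CO3, KI (cat.), acetone, reflux
Reagents that add atoms: none
Why: Williamson ether synthesis by SN2 at the primary α-chloroketone carbon (assisted by in situ Finkelstein exchange), which forms the future diaryl-ether C–O bond under mild conditions.

Step 4
Reactants: 6 1-(3,5-dibromo-2-methoxyphenoxy)propan-2-one; 7 sodium nitromalonaldehyde (monohydrate)
Product: 10 2-(3,5-dibromo-2-methoxyphenoxy)-4-nitrophenol, via open-chain enone nitronate 8 (not isolated), via sodium nitrophenolate 9 (not isolated)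
Conditions: 7·H2O (1.2 equiv), NaOH (1 equiv), EtOH/H2O, 0 °C → rt, 2–4 d, dark; then aq. HCl to pH 2
Reagents that add atoms: none
Why: Hydroxide reversibly forms both enolates of ketone 6; the methyl-side enolate adds to one formyl group of the non-enolizable nitromalonaldehyde anion and loses water to give the push–pull enone nitronate 8 (C3'–C4' formed; the order of the two condensations is immaterial), whose delocalization lets the chain rotate into the cisoid geometry needed for closure. The aryloxy-substituted enolate carbon then attacks the remaining formyl group (C1'–C6' formed), and a second dehydration with tautomerization gives the aromatic nitrophenolate 9, which acid releases as 10. The closest known reaction type is the classical condensation of acetone or dibenzyl ketone with sodium nitromalonaldehyde to 4-nitrophenols. Ring B closes in a favoured 6-(enolendo)-exo-trig aldol mode, the attacked carbonyl lying outside the forming ring. No stereocentre is created. The step needs only chemoselectivity for crossed over self-condensation, secured by the dialdehyde being a pure electrophile with more reactive carbonyls than the ketone and by irreversible aromatization, while regiochemistry is fixed because the dialdehyde is symmetric and the ketone carbonyl is flanked by exactly the CH3 and CH2OAr carbons that become C3' and C1'.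

Step 5
Reactants: 10 2-(3,5-dibromo-2-methoxyphenoxy)-4-nitrophenol
Product: 11 2-(3,5-dibromo-2-methoxyphenoxy)-4-nitrophenyl acetate
Conditions: Ac2O, pyridine, DMAP (cat.), CH2Cl2, 0 °C → rt
Reagents that add atoms: acetic anhydride, CC(=O)OC(C)=O
Why: DMAP-catalysed O-acylation masks the C2' hydroxyl so that it later neither directs bromine to C3' nor lets the para-aminophenol be oxidized to a quinone imine.

Step 6
Reactants: 11 2-(3,5-dibromo-2-methoxyphenoxy)-4-nitrophenyl acetate
Product: 12 4-amino-2-(3,5-dibromo-2-methoxyphenoxy)phenyl acetate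
Conditions: Fe powder, glacial AcOH, 50 °C; product used directly in step 7
Reagents that add atoms: none
Why: Béchamp-type dissolving-metal reduction of the nitro group; iron in acetic acid leaves aryl bromides alone and the acidic, non-nucleophilic medium keeps the aryl acetate intact.

Step 7
Reactants: 12 4-amino-2-(3,5-dibromo-2-methoxyphenoxy)phenyl acetate
Product: 13 4-amino-3,5-dibromo-2-(3,5-dibromo-2-methoxyphenoxy)phenyl acetate
Conditions: NBS (2.05 equiv), MeCN, 0 °C → rt
Reagents that add atoms: N-bromosuccinimide, O=C1CCC(=O)N1Br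
Why: Electrophilic aromatic bromination directed by the free amino group to its two ortho positions C4' and C6' (the para position carries the acetoxy group); C3' is meta to the amine and ring A is deactivated by two bromines, so two equivalents should stop at the dibromide.

Step 8
Reactants: 13 4-amino-3,5-dibromo-2-(3,5-dibromo-2-methoxyphenoxy)phenyl acetate
Product: 15 3,4,5-tribromo-2-(3,5-dibromo-2-methoxyphenoxy)phenyl acetate, via arenediazonium bromide 14 (not isolated)
Conditions: t-BuONO, CuBr2, MeCN, 0 °C → 60 °C
Reagents that add atoms: copper dibromide CuBr2, Br[Cu]Br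
Why: Sandmeyer bromination under aprotic alkyl nitrite/CuBr2 conditions (diazotization, single-electron reduction by copper, loss of N2, bromine transfer to the C5' aryl radical); the anhydrous medium spares the acetate, and the diazonium group is meta to the bridging oxygen, so ring closure onto ring A to a dibenzofuran is not possible.

Step 9
Reactants: 15 3,4,5-tribromo-2-(3,5-dibromo-2-methoxyphenoxy)phenyl acetate
Product: 16 3,4,5-tribromo-2-(3,5-dibromo-2-methoxyphenoxy)phenol (CNP0295171.0)
Conditions: HCl (ca. 1 M in MeOH), 40 °C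
Reagents that add atoms: none
Why: Acid-catalysed transesterification (methanolysis) of the aryl acetate frees the C2' hydroxyl, with the aryl methyl ether, diaryl ether and aryl bromides inert.

**Compound list**

1 | 3,5-dibromosalicylaldehyde (3,5-dibromo-2-hydroxybenzaldehyde) | O=Cc1cc(Br)cc(Br)c1O | starting material
2 | 3,5-dibromo-2-methoxybenzaldehyde | COc1c(Br)cc(Br)cc1C=O | intermediate
3 | 3,5-dibromo-2-methoxyphenyl formate | COc1c(Br)cc(Br)cc1OC=O | intermediate
4 | 3,5-dibromo-2-methoxyphenol | COc1c(Br)cc(Br)cc1O | intermediate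
5 | chloroacetone | CC(=O)CCl | starting material
6 | 1-(3,5-dibromo-2-methoxyphenoxy)propan-2-one | COc1c(Br)cc(Br)cc1OCC(C)=O | intermediate
7 | sodium nitromalonaldehyde (used as monohydrate) | [Na+].O=CC(C=O)=[N+]([O-])[O-] | starting material
8 | sodium salt of 6-(3,5-dibromo-2-methoxyphenoxy)-2-aci-nitro-5-oxohex-3-enal (open-chain mono-condensation product, alkene geometry not fixed) | [Na+].O=CC(=[N+]([O-])[O-])C=CC(=O)COc1cc(Br)cc(Br)c1OC | intermediate
9 | sodium 2-(3,5-dibromo-2-methoxyphenoxy)-4-nitrophenolate | [Na+].COc1c(Br)cc(Br)cc1Oc1cc([N+](=O)[O-])ccc1[O-] | intermediate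
10 | 2-(3,5-dibromo-2-methoxyphenoxy)-4-nitrophenol | COc1c(Br)cc(Br)cc1Oc1cc([N+](=O)[O-])ccc1O | intermediate
11 | 2-(3,5-dibromo-2-methoxyphenoxy)-4-nitrophenyl acetate | COc1c(Br)cc(Br)cc1Oc1cc([N+](=O)[O-])ccc1OC(C)=O | intermediate
12 | 4-amino-2-(3,5-dibromo-2-methoxyphenoxy)phenyl acetate | COc1c(Br)cc(Br)cc1Oc1cc(N)ccc1OC(C)=O | intermediate
13 | 4-amino-3,5-dibromo-2-(3,5-dibromo-2-methoxyphenoxy)phenyl acetate | COc1c(Br)cc(Br)cc1Oc1c(Br)c(N)c(Br)cc1OC(C)=O | intermediate
14 | 4-acetoxy-2,6-dibromo-3-(3,5-dibromo-2-methoxyphenoxy)benzenediazonium bromide (counter-ion nominal) | COc1c(Br)cc(Br)cc1Oc1c(Br)c([N+]#N)c(Br)cc1OC(C)=O.[Br-] | intermediate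
15 | 3,4,5-tribromo-2-(3,5-dibromo-2-methoxyphenoxy)phenyl acetate | COc1c(Br)cc(Br)cc1Oc1c(Br)c(Br)c(Br)cc1OC(C)=O | intermediate
16 | 3,4,5-tribromo-2-(3,5-dibromo-2-methoxyphenoxy)phenol | COc1c(Br)cc(Br)cc1Oc1c(O)cc(Br)c(Br)c1Br | target

**Step count**

Total steps: 9. Longest linear sequence: 9 (1 → 16).

**Steps most likely to fail**

1. Step 4. The aryloxyacetone may self-condense, or the sequence may stall at the open-chain stage, while the sparingly soluble ketone and the thermally fragile dialdehyde salt sit for days in aqueous base. Fallback, setting out from phenol 4 and returning at nitrophenol 10: ring B is bought instead of built and joined by metal-free O-arylation with a diaryliodonium salt. Commercial 2-iodo-4-nitrophenol is benzylated (BnBr, K2CO3, DMF) to 1-(benzyloxy)-2-iodo-4-nitrobenzene F1. This is oxidized (mCPBA, TsOH·H2O, MeCN, 60 °C) to 1-(benzyloxy)-2-[hydroxy(tosyloxy)iodo]-4-nitrobenzene F2, not isolated, and condensed in the same flask with 1,3,5-trimethoxybenzene to [2-(benzyloxy)-5-nitrophenyl](2,4,6-trimethoxyphenyl)iodonium tosylate F3. The phenoxide of 4 (K2CO3 or t-BuOK, THF/toluene, rt → 40 °C) should take up the electron-poor nitroaryl group selectively, the trimethoxyphenyl group leaving as the iodoarene, to give 1-(benzyloxy)-2-(3,5-dibromo-2-methoxyphenoxy)-4-nitrobenzene F4. BCl3 with pentamethylbenzene (CH2Cl2, −78 °C) should cleave the benzyl ether without touching the methyl ether, giving 10.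

2. Step 8. Diazotization of the hindered, weakly basic 2,6-dibromoaniline may be incomplete, the aryl radical may abstract hydrogen from the solvent (hydrodediazoniation), or the ester may be lost to give a para-diazoquinone. Fallback, setting out from nitrophenol 10 and returning at target 16: the phenol is carried as a methanesulfonate, which tolerates the strongly acidic classical Sandmeyer conditions for 2,6-dihaloanilines and also cannot transfer an acyl group to the amine in steps 6 and 7. Compound 10 with MsCl/Et3N (CH2Cl2, 0 °C) should give 2-(3,5-dibromo-2-methoxyphenoxy)-4-nitrophenyl methanesulfonate F5. Fe/AcOH reduces it to 4-amino-2-(3,5-dibromo-2-methoxyphenoxy)phenyl methanesulfonate F6. Br2 (2 equiv, AcOH, rt) gives 4-amino-3,5-dibromo-2-(3,5-dibromo-2-methoxyphenoxy)phenyl methanesulfonate F7. Nitrosylsulfuric acid (NaNO2 in conc. H2SO4, AcOH, 0–10 °C) forms 2,6-dibromo-3-(3,5-dibromo-2-methoxyphenoxy)-4-(methylsulfonyloxy)benzenediazonium hydrogensulfate F8, not isolated, which CuBr in 48% aq. HBr (60 °C) converts to 3,4,5-tribromo-2-(3,5-dibromo-2-methoxyphenoxy)phenyl methanesulfonate F9. KOH in MeOH/H2O/THF (60 °C, then acid) cleaves the sulfonate to 16.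

3. Step 2. Hydride rather than aryl migration in the Criegee adduct of this electron-poor, hindered aldehyde would divert material to the benzoic acid, or peracid addition may be sluggish. Fallback, setting out from aldehyde 1 and returning at phenol 4: the oxidation is run on the free salicylaldehyde, where the ortho-phenoxide drives aryl migration. Dakin oxidation of 1 (H2O2, aq. NaOH, rt, then acid) should give 3,5-dibromobenzene-1,2-diol F10. Methylation with MeI and one equivalent of weak base (NaHCO3 or Li2CO3, DMF, 40 °C) should take place at the more acidic hydroxyl, the one ortho and para to bromine, to give 4; the regiochemistry would be confirmed before proceeding.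

**Further compounds**

F1 | step 4 | 1-(benzyloxy)-2-iodo-4-nitrobenzene | O=[N+]([O-])c1ccc(OCc2ccccc2)c(I)c1
F2 | step 4 | 1-(benzyloxy)-2-[hydroxy(tosyloxy)iodo]-4-nitrobenzene | Cc1ccc(S(=O)(=O)OI(O)c2cc([N+](=O)[O-])ccc2OCc2ccccc2)cc1
F3 | step 4 | [2-(benzyloxy)-5-nitrophenyl](2,4,6-trimethoxyphenyl)iodonium 4-methylbenzenesulfonate | COc1cc(OC)c([I+]c2cc([N+](=O)[O-])ccc2OCc2ccccc2)c(OC)c1.Cc1ccc(S(=O)(=O)[O-])cc1
F4 | step 4 | 1-(benzyloxy)-2-(3,5-dibromo-2-methoxyphenoxy)-4-nitrobenzene | COc1c(Br)cc(Br)cc1Oc1cc([N+](=O)[O-])ccc1OCc1ccccc1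
F5 | step 8 | 2-(3,5-dibromo-2-methoxyphenoxy)-4-nitrophenyl methanesulfonate | COc1c(Br)cc(Br)cc1Oc1cc([N+](=O)[O-])ccc1OS(C)(=O)=O
F6 | step 8 | 4-amino-2-(3,5-dibromo-2-methoxyphenoxy)phenyl methanesulfonate | COc1c(Br)cc(Br)cc1Oc1cc(N)ccc1OS(C)(=O)=O
F7 | step 8 | 4-amino-3,5-dibromo-2-(3,5-dibromo-2-methoxyphenoxy)phenyl methanesulfonate | COc1c(Br)cc(Br)cc1Oc1c(Br)c(N)c(Br)cc1OS(C)(=O)=O
F8 | step 8 | 2,6-dibromo-3-(3,5-dibromo-2-methoxyphenoxy)-4-(methylsulfonyloxy)benzenediazonium hydrogensulfate | COc1c(Br)cc(Br)cc1Oc1c(Br)c([N+]#N)c(Br)cc1OS(C)(=O)=O.OS(=O)(=O)[O-]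
F9 | step 8 | 3,4,5-tribromo-2-(3,5-dibromo-2-methoxyphenoxy)phenyl methanesulfonate | COc1c(Br)cc(Br)cc1Oc1c(Br)c(Br)c(Br)cc1OS(C)(=O)=O
F10 | step 2 | 3,5-dibromobenzene-1,2-diol | Oc1cc(Br)cc(Br)c1O
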